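**Assumption:** the target SMILES has no stereocentre and gives no descriptor for the 3–6'' biaryl axis, so the compound is made as drawn with no stereocontrol.

**Retrosynthetic overview**
1. Target ⇐ global O-debenzylation of the fully assembled tetra-O-benzyl biflavone.
2. Ring C of the genkwanin half (the only ring built, and the last) ⇐ C-aroylation and cyclodehydration of a 2',6'-dihydroxydeoxybenzoin with 4-(benzyloxy)benzoyl chloride.
3. Key C–C bond (future C3 of the genkwanin half to C6 of the luteolin half, both natively nucleophilic carbons) ⇐ an enolonium (α-keto cation equivalent), made from the silyl enol ether of 2',6'-dihydroxy-4'-methoxyacetophenone and PhI(OH)OTs, captured by C6 of intact 7,3',4'-tri-O-benzylluteolin.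
4. The luteolin half (rings A, C and B) is bought complete; its free, chelated 5-OH is relied on to direct attack to C6.

**Route**

Step 1
Reactants: 1 luteolin
Product: 2 7,3',4'-tri-O-benzylluteolin (7-(benzyloxy)-2-[3,4-bis(benzyloxy)phenyl]-5-hydroxy-4H-chromen-4-one)
Conditions: BnBr (3.2 equiv), K2CO3 (3.5 equiv), DMF, rt
Reagents that add atoms: benzyl bromide, BrCc1ccccc1
Why: Williamson etherification in which the 7-, 3'- and 4'-OH groups are alkylated while the 5-OH, hydrogen-bonded to the C4 carbonyl, stays free at room temperature, leaving the chelated phenol needed to steer the key step; no stereocentre is formed.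

Step 2
Reactants: 3 2',6'-dihydroxy-4'-methoxyacetophenone
Product: 4 {[1-(4-methoxy-2,6-bis(trimethylsilyloxy)phenyl)ethenyl]oxy}trimethylsilane
Conditions: Me3SiOTf (3.6 equiv), Et3N (5 equiv), CH2Cl2, 0 °C to rt; pentane trituration, filtration, used crude
Reagents that add atoms: trimethylsilyl trifluoromethanesulfonate, C[Si](C)(C)OS(=O)(=O)C(F)(F)F
Why: Silyl enol ether formation by soft enolisation, with concurrent O-silylation of both chelated phenols, gives the enol donor for iodine transfer and masks the acidic OH groups; no stereocentre is formed.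

Step 3
Reactants: 4 {[1-(4-methoxy-2,6-bis(trimethylsilyloxy)phenyl)ethenyl]oxy}trimethylsilane; 2 7,3',4'-tri-O-benzylluteolin
Product: 7 7-(benzyloxy)-2-[3,4-bis(benzyloxy)phenyl]-6-[2-(2,6-dihydroxy-4-methoxyphenyl)-2-oxoethyl]-5-hydroxy-4H-chromen-4-one, via enolonium iodane 5 (not isolated), via bis-silyl deoxybenzoin 6 (not isolated)
Conditions: PhI(OH)OTs (1.3 equiv), BF3·OEt2 (1.3 equiv, promoter), CH2Cl2, −78 °C, then 4 (1.3 equiv), 10 min; then 2 (1.0 equiv), −78 to −20 °C; aq NaHCO3, THF/H2O, rt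
Reagents that add atoms: none
Why: Proposed new method: umpolung α-arylation through an enolonium species, in which the silyl enol ether exchanges onto BF3-activated PhI(OH)OTs to give the α-λ3-iodanyl ketone 5, whose CH2 carbon is a primary α-keto cation equivalent bearing the hypernucleofugal PhI group, and this carbon is attacked in a Friedel–Crafts-type displacement by C6 of 2 (ortho to the free chelated 5-OH, the position at which 5-hydroxy-7-alkoxyflavones are halogenated) with loss of PhI and rearomatisation, the closest known reaction type being the metal-free α-arylation of preformed ketone enolonium species by indoles and other electron-rich arenes; no stereocentre is formed.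

Step 4
Reactants: 7 7-(benzyloxy)-2-[3,4-bis(benzyloxy)phenyl]-6-[2-(2,6-dihydroxy-4-methoxyphenyl)-2-oxoethyl]-5-hydroxy-4H-chromen-4-one; 8 4-(benzyloxy)benzoyl chloride
Product: 10 7-(benzyloxy)-2-[3,4-bis(benzyloxy)phenyl]-6-{2-[4-(benzyloxy)phenyl]-5-hydroxy-7-methoxy-4-oxo-4H-chromen-3-yl}-5-hydroxy-4H-chromen-4-one, via β-diketone 9 (not isolated)
Conditions: LiN(SiMe3)2 (5.5 equiv), THF, −78 to −20 °C; 8 (1.1 equiv), −78 °C to rt; aq HCl quench; then p-TsOH·H2O (cat.), toluene, 80 °C
Reagents that add atoms: none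
Why: Baker–Venkataraman-type 1,3-diketone synthesis by C-aroylation of the lithium polyanion (any O-aroylated material rearranges to the same diketone), followed by acid-catalysed cyclodehydration of either of the two equivalent ortho-OH groups onto the new aroyl carbonyl to close the pyranone, as in flavone syntheses from unprotected polyhydroxy ketones; the enolisable CH of 9 disappears and no stereocentre remains.

Step 5
Reactants: 10 7-(benzyloxy)-2-[3,4-bis(benzyloxy)phenyl]-6-{2-[4-(benzyloxy)phenyl]-5-hydroxy-7-methoxy-4-oxo-4H-chromen-3-yl}-5-hydroxy-4H-chromen-4-one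
Product: 11 2-(3,4-dihydroxyphenyl)-5,7-dihydroxy-6-[5-hydroxy-2-(4-hydroxyphenyl)-7-methoxy-4-oxo-4H-chromen-3-yl]-4H-chromen-4-one (CNP0200311.0)
Conditions: H2 (1 atm), Pd/C (10 wt%), THF/MeOH, rt
Reagents that add atoms: none
Why: Catalytic hydrogenolysis cleaves the four aryl benzyl ethers while the methyl ether and the vinylogous-ester C2=C3 bonds of both chromones are left untouched at 1 atm; the product has no stereocentre.

**Compound list**
1 | luteolin | O=c1cc(-c2ccc(O)c(O)c2)oc2cc(O)cc(O)c12 | starting material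
2 | 7,3',4'-tri-O-benzylluteolin | O=c1cc(-c2ccc(OCc3ccccc3)c(OCc3ccccc3)c2)oc2cc(OCc3ccccc3)cc(O)c12 | intermediate
3 | 2',6'-dihydroxy-4'-methoxyacetophenone | CC(=O)c1c(O)cc(OC)cc1O | starting material
4 | {[1-(4-methoxy-2,6-bis(trimethylsilyloxy)phenyl)ethenyl]oxy}trimethylsilane | C=C(O[Si](C)(C)C)c1c(O[Si](C)(C)C)cc(OC)cc1O[Si](C)(C)C | intermediate
5 | enolonium iodane: 1-[4-methoxy-2,6-bis(trimethylsilyloxy)phenyl]-2-[phenyl(tosyloxy)-λ3-iodanyl]ethan-1-one | O=C(C[I](OS(=O)(=O)c1ccc(C)cc1)c1ccccc1)c1c(O[Si](C)(C)C)cc(OC)cc1O[Si](C)(C)C | intermediate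
6 | bis-silyl deoxybenzoin: 7-(benzyloxy)-2-[3,4-bis(benzyloxy)phenyl]-5-hydroxy-6-{2-[4-methoxy-2,6-bis(trimethylsilyloxy)phenyl]-2-oxoethyl}-4H-chromen-4-one | COc1cc(O[Si](C)(C)C)c(C(=O)Cc2c(OCc3ccccc3)cc3oc(-c4ccc(OCc5ccccc5)c(OCc5ccccc5)c4)cc(=O)c3c2O)c(O[Si](C)(C)C)c1 | intermediate
7 | deoxybenzoin: 7-(benzyloxy)-2-[3,4-bis(benzyloxy)phenyl]-6-[2-(2,6-dihydroxy-4-methoxyphenyl)-2-oxoethyl]-5-hydroxy-4H-chromen-4-one | COc1cc(O)c(C(=O)Cc2c(OCc3ccccc3)cc3oc(-c4ccc(OCc5ccccc5)c(OCc5ccccc5)c4)cc(=O)c3c2O)c(O)c1 | intermediate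
8 | 4-(benzyloxy)benzoyl chloride | O=C(Cl)c1ccc(OCc2ccccc2)cc1 | starting material
9 | β-diketone: 2-{7-(benzyloxy)-2-[3,4-bis(benzyloxy)phenyl]-5-hydroxy-4-oxo-4H-chromen-6-yl}-1-[4-(benzyloxy)phenyl]-3-(2,6-dihydroxy-4-methoxyphenyl)propane-1,3-dione (enolisable CH, no defined stereocentre) | COc1cc(O)c(C(=O)C(C(=O)c2ccc(OCc3ccccc3)cc2)c2c(OCc3ccccc3)cc3oc(-c4ccc(OCc5ccccc5)c(OCc5ccccc5)c4)cc(=O)c3c2O)c(O)c1 | intermediate
10 | tetra-O-benzyl biflavone: 7-(benzyloxy)-2-[3,4-bis(benzyloxy)phenyl]-6-{2-[4-(benzyloxy)phenyl]-5-hydroxy-7-methoxy-4-oxo-4H-chromen-3-yl}-5-hydroxy-4H-chromen-4-one | COc1cc(O)c2c(=O)c(-c3c(OCc4ccccc4)cc4oc(-c5ccc(OCc6ccccc6)c(OCc6ccccc6)c5)cc(=O)c4c3O)c(-c3ccc(OCc4ccccc4)cc3)oc2c1 | intermediate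
11 | CNP0200311.0: 2-(3,4-dihydroxyphenyl)-5,7-dihydroxy-6-[5-hydroxy-2-(4-hydroxyphenyl)-7-methoxy-4-oxo-4H-chromen-3-yl]-4H-chromen-4-one | COc1cc(O)c2c(=O)c(-c3c(O)cc4oc(-c5ccc(O)c(O)c5)cc(=O)c4c3O)c(-c3ccc(O)cc3)oc2c1 | target

**Totals**
Total step count: 5. Longest linear sequence: 4 steps (1 → 2 → 7 → 10 → 11, or 3 → 4 → 7 → 10 → 11).

**Steps most likely to fail, with fallbacks**

Step 3 (key coupling) is the main risk. The enolonium may attack C8 instead of C6, the flavone ring A may be too weak a nucleophile, or the enolonium may be lost to O-attack or α-tosyloxylation. The fallback sets out from 2. It is iodinated at C6 (BnMe3N·ICl2, CaCO3, CH2Cl2/MeOH, rt; the free 5-OH directs ortho) to give 7-(benzyloxy)-2-[3,4-bis(benzyloxy)phenyl]-5-hydroxy-6-iodo-4H-chromen-4-one F1. F1 is then joined to silyl enol ether 4 by palladium-catalysed enolate α-arylation (Pd(dba)2, P(t-Bu)3, ZnF2, CsF, DMF, 80 °C), and aqueous work-up returns the route to 7. This reverts to normal polarity (enolate nucleophile, aryl electrophile) and fixes the position by the halogen.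

Step 4 (aroylation and ring closure) is the second risk. C-acylation at the crowded benzylic carbon may be slow, and the 5''-OH of the luteolin half could close a benzofuran in competition with the pyranone. The fallback sets out from 7. It is condensed with 4-(benzyloxy)benzaldehyde (piperidine, EtOH, reflux; Knoevenagel condensation, then 6-endo oxa-Michael closure, which is favoured over the 5-endo alternative from the 5''-OH) to give 2-[4-(benzyloxy)phenyl]-3-{7-(benzyloxy)-2-[3,4-bis(benzyloxy)phenyl]-5-hydroxy-4-oxo-4H-chromen-6-yl}-5-hydroxy-7-methoxychroman-4-one F2 (diastereomer mixture; both stereocentres are erased next). Dehydrogenation of F2 with DDQ (dioxane, 80 °C) returns the route to 10.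

Step 5 (global debenzylation) is the third risk. Hydrogenolysis may be incomplete on the poorly soluble, crowded substrate, or the C2''=C3'' bond of the luteolin half may be partly reduced. The fallback sets out from 10 and replaces reductive cleavage by Lewis-acid dealkylation with a cation trap (BCl3, pentamethylbenzene, CH2Cl2, −78 °C; the 7-OMe group survives at this temperature). It arrives directly at 11 and makes no new compound.

**Further compounds**
F1 | step 3 | 7-(benzyloxy)-2-[3,4-bis(benzyloxy)phenyl]-5-hydroxy-6-iodo-4H-chromen-4-one | O=c1cc(-c2ccc(OCc3ccccc3)c(OCc3ccccc3)c2)oc2cc(OCc3ccccc3)c(I)c(O)c12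
F2 | step 4 | 2-[4-(benzyloxy)phenyl]-3-{7-(benzyloxy)-2-[3,4-bis(benzyloxy)phenyl]-5-hydroxy-4-oxo-4H-chromen-6-yl}-5-hydroxy-7-methoxychroman-4-one (diastereomer mixture, stereocentres undefined) | COc1cc(O)c2c(c1)OC(c1ccc(OCc3ccccc3)cc1)C(c1c(OCc3ccccc3)cc3oc(-c4ccc(OCc5ccccc5)c(OCc5ccccc5)c4)cc(=O)c3c1O)C2=O
F0 | step 5 | none | none
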